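**Plan** (labdane numbering: decalin C1–C10, C11 on C9, C17 on C8, C18/C19 on C4, C20 on C10; β = face of the C10 methyl)
1. Feature: ring B (C5–C10) has its oxygen on C7 para to the methyl-bearing quaternary C10 and one-carbon groups on C8 (C17) and C9 (C11). It is a pentasubstituted p-cresol in reduced form, so ring A can be closed onto an aromatic ring B by oxidative dearomatisation.
2. Cuts, in retrosynthetic order: C12=C13 and C15–OO (dioxepine ring), C11–OO, C11–C12, the C8=C17/C7/C5/C9 adjustments back to a cross-conjugated dienone, C1–C10 (key step, silicon leaving C3), C3–Si, C2=C3, the C4–aryl bond, aryl C–O.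
3. Forward: the arene that becomes ring B is substituted first, and ring A closes in the key step. Ring B is then reduced to the trans-decalin and given its C7 alcohol and C8 methylene, the side chain is grown from C11, and the seven-membered peroxide ring closes last by metathesis.
4. Stereochemistry: C3 of the allylsilane comes from a copper-catalysed enantioselective allylic silylation, and C10 from C3 by anti-SE2′ transfer. C9, C8 (transient carbinol), C5 and C7 follow from C10 by substrate control. C11 comes from a 1,3-allylic-strain-controlled ene reaction of singlet oxygen, and C15 is set by equilibration.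

Key step: step 11

Assumption: C15 is a ring–chain equilibrating hemiperoxyacetal carbon, and the (15R) epimer drawn is taken to be the one favoured at equilibrium.

Step 1
Reactants: 1 2,6-dimethylbenzoic acid
Product: 2 3,5-dibromo-2,6-dimethylbenzoic acid
Conditions: Br2 (2.3 equiv), FeBr3 (5 mol%), AcOH, 50 °C
Reagents that add atoms: bromine, BrBr
Why: Electrophilic aromatic bromination, in which both methyl groups direct to C3 and C5 (ortho/para to methyl, meta to the carboxyl group) and C4, meta to both methyls, stays free.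

Step 2
Reactants: 2 3,5-dibromo-2,6-dimethylbenzoic acid
Product: 3 methyl 3,5-dibromo-2,6-dimethylbenzoate
Conditions: MeI, K2CO3, DMF, 25 °C
Reagents that add atoms: iodomethane, CI
Why: SN2 O-alkylation of the carboxylate avoids the Fischer esterification that fails for 2,6-disubstituted benzoic acids.

Step 3
Reactants: 3 methyl 3,5-dibromo-2,6-dimethylbenzoate
Product: 6 methyl 3-bromo-5-hydroxy-2,6-dimethylbenzoate, via arylmagnesium chloride 4 (not isolated), via dimethyl arylboronate 5 (not isolated)
Conditions: i-PrMgCl·LiCl (1.1 equiv), THF, 0 °C; B(OMe)3, 0 → 25 °C; then AcOH, 30% H2O2, 0 → 25 °C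
Reagents that add atoms: hydrogen peroxide, OO
Why: Bromine–magnesium exchange should stop after one bromide because the first aryl–magnesium bond deactivates the second, the doubly ortho-shielded ester is not attacked, and borylation followed by peroxide oxidation of the boronate turns the C–Mg bond into the phenol, so the symmetric dibromide is desymmetrised without a statistical coupling.

Step 4
Reactants: 6 methyl 3-bromo-5-hydroxy-2,6-dimethylbenzoate
Product: 7 methyl 3-bromo-2,6-dimethyl-5-(triisopropylsilyloxy)benzoate
Conditions: TIPSCl, imidazole, DMF, 25 °C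
Reagents that add atoms: triisopropylsilyl chloride, CC(C)[Si](Cl)(C(C)C)C(C)C
Why: Silylation of the phenol, the triisopropylsilyl ether being chosen because it should withstand the carbonate base, the hydride and the methoxide of steps 5 to 9.

Step 5
Reactants: 7 methyl 3-bromo-2,6-dimethyl-5-(triisopropylsilyloxy)benzoate; 8 2-methylpropanal
Product: 9 methyl 2,6-dimethyl-3-(2-methyl-1-oxopropan-2-yl)-5-(triisopropylsilyloxy)benzoate
Conditions: Pd(OAc)2 (2 mol%), rac-BINAP (3 mol%), Cs2CO3, dioxane, 80 °C
Reagents that add atoms: none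
Why: Palladium-catalysed α-arylation of an α-branched aldehyde (enolate arylation of the Buchwald–Hartwig type) forms the quaternary benzylic carbon C4 directly at the aldehyde oxidation level.

Step 6
Reactants: 9 methyl 2,6-dimethyl-3-(2-methyl-1-oxopropan-2-yl)-5-(triisopropylsilyloxy)benzoate; 10 triethyl phosphonoacetate
Product: 12 (E)-enoate (ethyl 4-aryl-4-methylpent-2-enoate), via sodium phosphonate anion 11 (not isolated)
Conditions: NaH, THF, 0 → 25 °C
Reagents that add atoms: none
Why: Horner–Wadsworth–Emmons olefination of the non-enolisable neopentyl aldehyde should give the (E)-enoate.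

Step 7
Reactants: 12 (E)-enoate
Product: 13 (E)-allylic alcohol (4-aryl-4-methylpent-2-en-1-ol)
Conditions: i-Bu2AlH (2.2 equiv), CH2Cl2, −78 °C
Reagents that add atoms: none
Why: Low-temperature 1,2-reduction of the unhindered enoate by diisobutylaluminium hydride, the aryl methyl ester being shielded from hydride by its two ortho methyl groups.

Step 8
Reactants: 13 (E)-allylic alcohol
Product: 14 (E)-allylic diethyl phosphate
Conditions: ClP(O)(OEt)2, pyridine, DMAP (cat.), CH2Cl2, 0 °C
Reagents that add atoms: diethyl chlorophosphate, CCOP(=O)(Cl)OCC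
Why: Phosphorylation of the primary allylic alcohol supplies the leaving group for the SN2′ substitution.

Step 9
Reactants: 14 (E)-allylic diethyl phosphate; 15 2-[dimethyl(phenyl)silyl]-4,4,5,5-tetramethyl-1,3,2-dioxaborolane
Product: 16 (3R)-allylsilane as its triisopropylsilyl ether
Conditions: CuCl (5 mol%), chiral C2-symmetric imidazolinium chloride (NHC precursor, 6 mol%, enantiomer chosen for 3R), NaOMe (1.5 equiv), THF, 0 °C
Reagents that add atoms: none
Why: Copper-catalysed enantioselective γ-selective (SN2′) allylic silylation, in which the NHC-bound silylcopper species adds to C3 of the (E)-allylic phosphate and expels phosphate to give the branched α-chiral allylsilane, the C3 configuration being set by the ligand.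

Step 10
Reactants: 16 (3R)-allylsilane as its triisopropylsilyl ether
Product: 17 methyl 3-[(3R)-3-[dimethyl(phenyl)silyl]-2-methylpent-4-en-2-yl]-5-hydroxy-2,6-dimethylbenzoate
Conditions: Bu4NF, AcOH, THF, 0 °C
Reagents that add atoms: none
Why: Fluoride cleaves the aryl silyl ether far faster than the C–Si bond of the allylsilane, and acetic acid buffers the phenoxide.

Step 11
Reactants: 17 methyl 3-[(3R)-3-[dimethyl(phenyl)silyl]-2-methylpent-4-en-2-yl]-5-hydroxy-2,6-dimethylbenzoate
Product: 19 methyl (8aS)-2,5,5,8a-tetramethyl-3-oxo-3,5,8,8a-tetrahydronaphthalene-1-carboxylate (bicyclic dienone), via aryloxyiodane 18 (not isolated)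
Conditions: PhI(OAc)2 (1.1 equiv), (CF3)2CHOH, −40 → 0 °C
Reagents that add atoms: none
Why: Proposed new method: PhI(OAc)2 in the fluoro alcohol converts the phenol through aryloxyiodane 18 into a phenoxonium ion whose para carbon C10 is attacked by the terminal alkene carbon C1 of the tethered allylsilane, and the β-silyl cation then loses silicon to leave the C2=C3 alkene and the cross-conjugated dienone; the closest known reactions are the trivalent-iodine para-allylation of 4-alkylphenols by allylsilanes and the anti-SE2′ reactions of α-chiral allylsilanes with carbon electrophiles. Ring A closes in a six-membered mode with both carbons of the reacting π-bond inside the new ring (6-endo with respect to the alkene), C4 being held in the plane of the arene. The only new stereocentre, C10, is controlled by the silicon-bearing C3: the C–Si bond must lie anti to the forming C1–C10 bond with H3 in the allyl plane, so the (R)-silane can reach only one face of C10 and should give the (S)-dienone. The step needs attack at the methyl-bearing para carbon C10 and not at the free ortho carbon C6, which would lead to a rearomatised tetralin; this is secured by the larger positive charge at the para position of the phenoxonium ion, by its tertiary character, and by the iodanyl group on oxygen, which shields both ortho carbons while the nucleophile arrives. Protodesilylation is held back by the low temperature and the short reaction time in a weakly nucleophilic solvent.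

Step 12
Reactants: 19 bicyclic dienone
Product: 20 methyl (8aS)-2,5,5,8a-tetramethyl-3-oxo-3,5,6,7,8,8a-hexahydronaphthalene-1-carboxylate
Conditions: H2 (1 atm, 1 equiv), Pd/C (5%), EtOAc, 25 °C
Reagents that add atoms: none
Why: Catalytic hydrogenation should take the cis-disubstituted ring-A alkene first, the tetrasubstituted C8=C9 and the neopentyl-flanked C5=C6 bonds being much slower, and C1 thereby stops being allylic, which removes the risk of reductive C1–C10 fragmentation in step 13.

Step 13
Reactants: 20 ring-A-saturated dienone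
Product: 22 5-en-7-one keto ester (8α-methyl and 9β-CO2Me), via keto ester epimers 21 (not isolated)
Conditions: Zn dust, AcOH, 25 °C; then NaOMe (0.2 equiv), MeOH, 25 °C
Reagents that add atoms: none
Why: Zinc in acetic acid reduces the doubly activated C8=C9 bond of the ene-1,4-dicarbonyl unit selectively (dissolving-metal conjugate reduction), and methoxide equilibration places the C9 ester and the C8 methyl equatorial, so that C9 (β ester, α hydrogen) is set by thermodynamic relay from C10.

Step 14
Reactants: 22 5-en-7-one keto ester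
Product: 24 8α-hydroxy-8β-methyl 5-en-7-one ester, via potassium dienolate 23 (not isolated)
Conditions: KN(SiMe3)2 (1.1 equiv), THF, −78 °C; 2-(phenylsulfonyl)-3-phenyloxaziridine, −78 °C; aq. NH4Cl
Reagents that add atoms: 2-(phenylsulfonyl)-3-phenyloxaziridine, O=S(=O)(c1ccccc1)N1OC1c1ccccc1
Why: The ketone can enolise only towards C8 because C6 is vinylic, and oxaziridine hydroxylation of the dienolate (Davis-type enolate oxidation) should deliver oxygen to the α face, anti to the axial C10 methyl and to the β ester on C9, giving the 8α carbinol.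

Step 15
Reactants: 24 8α-hydroxy-8β-methyl 5-en-7-one ester
Product: 25 trans-decalin 8α-hydroxy-7-oxo ester (5α-H)
Conditions: H2 (4 atm), Pd/C (10%), EtOAc, 25 °C
Reagents that add atoms: none
Why: Heterogeneous hydrogenation of the remaining enone bond should add hydrogen to the α face because the β face is blocked by the axial methyl groups on C4, C8 and C10, which sets the 5α hydrogen and the trans ring fusion (the outcome known for steroidal 5-en-7-ones).

Step 16
Reactants: 25 trans-decalin 8α-hydroxy-7-oxo ester
Product: 27 7-oxo-8(17)-methylene 9β-ester, via chlorosulfite 26 (not isolated)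
Conditions: SOCl2, pyridine, CH2Cl2, −78 → 0 °C
Reagents that add atoms: none
Why: E2 dehydration of the tertiary α-ketol through its chlorosulfite, in which the equatorial leaving group allows only the methyl hydrogens to become anti-periplanar, so the exocyclic C8=C17 alkene should form in preference to the C8=C9 isomer (the selectivity known for 8α-hydroxy labdanes and drimanes).

Step 17
Reactants: 27 7-oxo-8(17)-methylene 9β-ester
Product: 28 7β-hydroxy-8(17)-methylene 9β-ester
Conditions: NaBH4, CeCl3·7H2O, MeOH, −78 → −20 °C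
Reagents that add atoms: none
Why: Luche reduction gives 1,2-reduction of the enone, and axial hydride attack from the α face of the chair should furnish the equatorial 7β alcohol while the ester is untouched.

Step 18
Reactants: 28 7β-hydroxy-8(17)-methylene 9β-ester
Product: 29 7β-tert-butyldimethylsilyl ether of 28
Conditions: TBSOTf, 2,6-lutidine, CH2Cl2, 0 °C
Reagents that add atoms: tert-butyldimethylsilyl triflate, CC(C)(C)[Si](C)(C)OS(=O)(=O)C(F)(F)F
Why: Silylation masks the allylic alcohol so that it neither consumes hydride or ylide nor directs singlet oxygen to the exocyclic alkene in step 22.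

Step 19
Reactants: 29 silyl ether ester
Product: 30 primary alcohol (C11 hydroxymethyl on C9)
Conditions: i-Bu2AlH (2.5 equiv), CH2Cl2, −78 → 0 °C
Reagents that add atoms: none
Why: Diisobutylaluminium hydride reduces the hindered ester to the primary alcohol without touching the alkene or the silyl ether.

Step 20
Reactants: 30 primary alcohol
Product: 31 aldehyde (C11 formyl on C9)
Conditions: Dess–Martin periodinane, CH2Cl2, 0 → 25 °C
Reagents that add atoms: none
Why: Dess–Martin oxidation under near-neutral conditions should give the β,γ-unsaturated aldehyde without epimerising C9 or moving the alkene into conjugation, and the crude aldehyde is used at once.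

Step 21
Reactants: 31 aldehyde; 32 ethyltriphenylphosphonium bromide
Product: 34 (11Z)-propenyl compound, via phosphorus ylide 33 (not isolated)
Conditions: KN(SiMe3)2, THF, −78 → 0 °C
Reagents that add atoms: none
Why: Salt-free Wittig reaction of the non-stabilised ylide with the hindered aldehyde should give the (Z)-alkene, and the low temperature keeps the C9 stereocentre intact.

Step 22
Reactants: 34 (11Z)-propenyl compound
Product: 35 (11S)-allylic hydroperoxide (C9–CH(OOH)–CH=CH2)
Conditions: O2, tetraphenylporphyrin (cat.), visible light, CH2Cl2, −20 °C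
Reagents that add atoms: dioxygen, O=O
Why: Schenck ene reaction of singlet oxygen, in which 1,3-allylic strain holds H9 in the plane of the (Z)-alkene so that hydrogen is taken only from the methyl group and oxygen adds to C11 on the face turned towards the flat C8 methylene and away from the quaternary C10, which should give the (11S) hydroperoxide, while the exocyclic alkene, deactivated by the allylic silyloxy group, reacts more slowly.

Step 23
Reactants: 36 methyl 4,4-dimethoxybutanoate
Product: 37 4,4-dimethoxybutanal
Conditions: i-Bu2AlH (1.05 equiv), CH2Cl2, −78 °C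
Reagents that add atoms: none
Why: Partial reduction of the ester to the aldehyde through the aluminium hemiacetal that is stable at −78 °C.

Step 24
Reactants: 37 4,4-dimethoxybutanal
Product: 39 4,4-dimethoxy-2-methylidenebutanal, via Mannich base 38 (not isolated)
Conditions: CH2=NMe2+ I−, Et3N, CH2Cl2, 25 °C
Reagents that add atoms: N,N-dimethylmethyleneiminium iodide (Eschenmoser's salt), C=[N+](C)C.[I-]
Why: Mannich reaction with Eschenmoser's salt followed by elimination of dimethylamine (α-methylenation of an aldehyde).

Step 25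
Reactants: 35 (11S)-allylic hydroperoxide; 39 4,4-dimethoxy-2-methylidenebutanal (3 equiv)
Product: 40 mixed methyl peroxyacetal (C11–O–O–C15H(OMe)–C14H2–C13(=CH2)–CHO)
Conditions: PPTS (cat.), 4 Å molecular sieves, CH2Cl2, 25 °C
Reagents that add atoms: none
Why: Acid-catalysed acetal exchange, in which the hydroperoxide replaces one methoxy group of the dimethyl acetal through the oxocarbenium ion; both C15 epimers are carried on because this centre is equilibrated in step 27.

Step 26
Reactants: 40 mixed methyl peroxyacetal
Product: 41 cyclic methyl peroxyacetal (3-methoxy-4,7-dihydro-3H-1,2-dioxepine-5-carbaldehyde attached through C7 of the heterocycle to C9)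
Conditions: second-generation Hoveyda–Grubbs catalyst RuCl2(H2IMes)(=CH–C6H4-2-O-i-Pr) (5 mol%), toluene, 40 °C
Reagents that add atoms: none
Why: Ring-closing metathesis, in which the catalyst loads on the monosubstituted vinyl group and closes onto the 2-substituted acrolein unit; the seven-membered ring forces C11 and C14 cis on the new C12=C13 bond, which is the (E)-enal geometry of the target, and the hindered exocyclic methylene cannot compete.

Step 27
Reactants: 41 cyclic methyl peroxyacetal
Product: 42 CNP0269954.2 (target)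
Conditions: 48% aq. HF, MeCN, 0 → 25 °C
Reagents that add atoms: water, O
Why: Aqueous hydrofluoric acid removes the silyl ether and hydrolyses the methyl peroxyacetal to the hemiperoxyacetal, whose ring–chain equilibration should settle C15 in the favoured configuration.

**Compound list**
1 | 2,6-dimethylbenzoic acid | Cc1cccc(C)c1C(=O)O | starting material
2 | 3,5-dibromo-2,6-dimethylbenzoic acid | Cc1c(Br)cc(Br)c(C)c1C(=O)O | intermediate
3 | methyl 3,5-dibromo-2,6-dimethylbenzoate | COC(=O)c1c(C)c(Br)cc(Br)c1C | intermediate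
4 | [5-bromo-3-(methoxycarbonyl)-2,4-dimethylphenyl]magnesium chloride | COC(=O)c1c(C)c(Br)cc([Mg]Cl)c1C | intermediate
5 | dimethyl [5-bromo-3-(methoxycarbonyl)-2,4-dimethylphenyl]boronate | COC(=O)c1c(C)c(Br)cc(B(OC)OC)c1C | intermediate
6 | methyl 3-bromo-5-hydroxy-2,6-dimethylbenzoate | COC(=O)c1c(C)c(O)cc(Br)c1C | intermediate
7 | methyl 3-bromo-2,6-dimethyl-5-(triisopropylsilyloxy)benzoate | COC(=O)c1c(C)c(O[Si](C(C)C)(C(C)C)C(C)C)cc(Br)c1C | intermediate
8 | 2-methylpropanal | CC(C)C=O | starting material
9 | methyl 2,6-dimethyl-3-(2-methyl-1-oxopropan-2-yl)-5-(triisopropylsilyloxy)benzoate | COC(=O)c1c(C)c(O[Si](C(C)C)(C(C)C)C(C)C)cc(C(C)(C)C=O)c1C | intermediate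
10 | triethyl phosphonoacetate | CCOC(=O)CP(=O)(OCC)OCC | starting material
11 | sodium salt of triethyl phosphonoacetate | CCOC(=O)[CH-]P(=O)(OCC)OCC.[Na+] | intermediate
12 | methyl 3-[(3E)-5-ethoxy-2-methyl-5-oxopent-3-en-2-yl]-2,6-dimethyl-5-(triisopropylsilyloxy)benzoate | CCOC(=O)/C=C/C(C)(C)c1cc(O[Si](C(C)C)(C(C)C)C(C)C)c(C)c(C(=O)OC)c1C | intermediate
13 | methyl 3-[(3E)-5-hydroxy-2-methylpent-3-en-2-yl]-2,6-dimethyl-5-(triisopropylsilyloxy)benzoate | COC(=O)c1c(C)c(O[Si](C(C)C)(C(C)C)C(C)C)cc(C(C)(C)/C=C/CO)c1C | intermediate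
14 | methyl 3-[(3E)-5-(diethoxyphosphoryloxy)-2-methylpent-3-en-2-yl]-2,6-dimethyl-5-(triisopropylsilyloxy)benzoate | COC(=O)c1c(C)c(O[Si](C(C)C)(C(C)C)C(C)C)cc(C(C)(C)/C=C/COP(=O)(OCC)OCC)c1C | intermediate
15 | 2-[dimethyl(phenyl)silyl]-4,4,5,5-tetramethyl-1,3,2-dioxaborolane | CC1(C)OB(OC1(C)C)[Si](C)(C)c1ccccc1 | starting material
16 | methyl 3-[(3R)-3-[dimethyl(phenyl)silyl]-2-methylpent-4-en-2-yl]-2,6-dimethyl-5-(triisopropylsilyloxy)benzoate | COC(=O)c1c(C)c(O[Si](C(C)C)(C(C)C)C(C)C)cc(C(C)(C)[C@@H](C=C)[Si](C)(C)c2ccccc2)c1C | intermediate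
17 | methyl 3-[(3R)-3-[dimethyl(phenyl)silyl]-2-methylpent-4-en-2-yl]-5-hydroxy-2,6-dimethylbenzoate | COC(=O)c1c(C)c(O)cc(C(C)(C)[C@@H](C=C)[Si](C)(C)c2ccccc2)c1C | intermediate
18 | acetoxy(phenyl)-λ3-iodanyl ether of phenol 17 | COC(=O)c1c(C)c(OI(OC(C)=O)c2ccccc2)cc(C(C)(C)[C@@H](C=C)[Si](C)(C)c2ccccc2)c1C | intermediate
19 | methyl (8aS)-2,5,5,8a-tetramethyl-3-oxo-3,5,8,8a-tetrahydronaphthalene-1-carboxylate (C5=C6, C8=C9 and C2=C3 in target numbering) | COC(=O)C1=C(C)C(=O)C=C2C(C)(C)C=CC[C@]12C | intermediate
20 | methyl (8aS)-2,5,5,8a-tetramethyl-3-oxo-3,5,6,7,8,8a-hexahydronaphthalene-1-carboxylate | COC(=O)C1=C(C)C(=O)C=C2C(C)(C)CCC[C@]12C | intermediate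
21 | 5-en-7-one keto ester as crude mixture of C8 and C9 epimers | COC(=O)C1C(C)C(=O)C=C2C(C)(C)CCC[C@]12C | intermediate
22 | 5-en-7-one keto ester: 8α-methyl (8β-H), 9β-CO2Me (9α-H), 10β-methyl | C[C@H]1[C@H](C(=O)OC)[C@@]2(C)CCCC(C)(C)C2=CC1=O | intermediate
23 | potassium dienolate of 22 (C7–O−, C7=C8, C5=C6) | CC1=C([O-])C=C2C(C)(C)CCC[C@]2(C)[C@H]1C(=O)OC.[K+] | intermediate
24 | 8α-hydroxy-8β-methyl 5-en-7-one 9β-ester | C[C@]1(O)[C@H](C(=O)OC)[C@@]2(C)CCCC(C)(C)C2=CC1=O | intermediate
25 | trans-decalin (5α-H, 10β-methyl) 8α-hydroxy-8β-methyl-7-oxo 9β-ester | C[C@]1(O)[C@H](C(=O)OC)[C@@]2(C)CCCC(C)(C)[C@@H]2CC1=O | intermediate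
26 | chlorosulfite of the 8α-hydroxy group of 25 | C[C@]1(OS(Cl)=O)[C@H](C(=O)OC)[C@@]2(C)CCCC(C)(C)[C@@H]2CC1=O | intermediate
27 | trans-decalin 7-oxo-8(17)-methylene 9β-ester | C=C1[C@H](C(=O)OC)[C@@]2(C)CCCC(C)(C)[C@@H]2CC1=O | intermediate
28 | trans-decalin 7β-hydroxy-8(17)-methylene 9β-ester | C=C1[C@H](C(=O)OC)[C@@]2(C)CCCC(C)(C)[C@@H]2C[C@@H]1O | intermediate
29 | 7β-(tert-butyldimethylsilyloxy)-8(17)-methylene 9β-ester | C=C1[C@H](C(=O)OC)[C@@]2(C)CCCC(C)(C)[C@@H]2C[C@@H]1O[Si](C)(C)C(C)(C)C | intermediate
30 | 7β-silyloxy-8(17)-methylene 9β-hydroxymethyl decalin | C=C1[C@H](CO)[C@@]2(C)CCCC(C)(C)[C@@H]2C[C@@H]1O[Si](C)(C)C(C)(C)C | intermediate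
31 | 7β-silyloxy-8(17)-methylene 9β-carbaldehyde | C=C1[C@H](C=O)[C@@]2(C)CCCC(C)(C)[C@@H]2C[C@@H]1O[Si](C)(C)C(C)(C)C | intermediate
32 | ethyltriphenylphosphonium bromide | CC[P+](c1ccccc1)(c1ccccc1)c1ccccc1.[Br-] | starting material
33 | ethylidenetriphenylphosphorane | CC=P(c1ccccc1)(c1ccccc1)c1ccccc1 | intermediate
34 | 7β-silyloxy-8(17)-methylene 9β-[(Z)-prop-1-enyl] decalin | C=C1[C@H](/C=C\C)[C@@]2(C)CCCC(C)(C)[C@@H]2C[C@@H]1O[Si](C)(C)C(C)(C)C | intermediate
35 | 7β-silyloxy-8(17)-methylene 9β-[(1S)-1-hydroperoxyprop-2-enyl] decalin (11S) | C=C1[C@H]([C@@H](OO)C=C)[C@@]2(C)CCCC(C)(C)[C@@H]2C[C@@H]1O[Si](C)(C)C(C)(C)C | intermediate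
36 | methyl 4,4-dimethoxybutanoate | COC(=O)CCC(OC)OC | starting material
37 | 4,4-dimethoxybutanal | O=CCCC(OC)OC | intermediate
38 | 2-[(dimethylamino)methyl]-4,4-dimethoxybutanal | CN(C)CC(C=O)CC(OC)OC | intermediate
39 | 4,4-dimethoxy-2-methylidenebutanal | C=C(C=O)CC(OC)OC | intermediate
40 | mixed methyl peroxyacetal of 35 and 39 (11S; C15 epimers) | C=C1[C@H]([C@@H](OOC(OC)CC(=C)C=O)C=C)[C@@]2(C)CCCC(C)(C)[C@@H]2C[C@@H]1O[Si](C)(C)C(C)(C)C | intermediate
41 | 7β-silyloxy cyclic methyl peroxyacetal (11S; C15 epimers; C12=C13 in the dioxepine) | C=C1[C@H]([C@@H]2C=C(C=O)CC(OC)OO2)[C@@]2(C)CCCC(C)(C)[C@@H]2C[C@@H]1O[Si](C)(C)C(C)(C)C | intermediate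
42 | CNP0269954.2 | C=C1[C@H]([C@@H]2C=C(C=O)C[C@H](O)OO2)[C@@]2(C)CCCC(C)(C)[C@@H]2C[C@@H]1O | target

**Step count and risks**
Total steps: 27. Longest linear sequence: 25 (steps 1–22 and 25–27); the two-step branch to 39 (steps 23–24) joins at step 25.

Steps most likely to fail:

Step 11. The allylsilane may attack the free ortho carbon C6 and the product rearomatise, it may be protodesilylated before it cyclises, or the chirality transfer may be eroded by a syn pathway. The fallback uses known reactions only, sets out from aldehyde 9 and returns at dienone 19. Wittig methylenation of 9 (Ph3P=CH2) gives methyl 2,6-dimethyl-3-(2-methylbut-3-en-2-yl)-5-(triisopropylsilyloxy)benzoate F1, and Bu4NF/AcOH frees the phenol F2. PhI(OAc)2 with allyltrimethylsilane in (CF3)2CHOH performs the known intermolecular para-allylation of a 4-alkylphenol to give the racemic 4-allyl-4-methyl dienone F3. Ring-closing metathesis with the second-generation Grubbs catalyst RuCl2(H2IMes)(PCy3)(=CHPh) closes ring A to the racemic bicyclic dienone F4. Chromatography on a chiral stationary phase separates F4 into 19 and its enantiomer F5.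

Step 22. Facial selectivity at C11 may be poor, or the ene reaction may compete at the exocyclic alkene. The fallback sets out from aldehyde 31 and returns at hydroperoxide 35, with reagent control in place of substrate control. Vinylmagnesium bromide gives the allylic alcohol epimers F6, and Dess–Martin oxidation gives the vinyl ketone F7. Corey–Bakshi–Shibata reduction (2-methyl-CBS-oxazaborolidine of the enantiomer that gives 11R, BH3·SMe2) gives the (11R)-allylic alcohol F8. Mesylation (MsCl, Et3N) gives the mesylate F9, and SN2 displacement with anhydrous H2O2 in ether at low temperature, with inversion, gives 35.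

Step 26. The peroxide may decompose the ruthenium carbene, or ring closure onto the electron-poor 1,1-disubstituted alkene may be too slow. The fallback sets out from hydroperoxide 35 and returns at target 42; it forms the C12=C13 bond intermolecularly and closes the peroxide ring last. 2-Methoxypropene with PPTS protects 35 as the 2-methoxyprop-2-yl peroxyketal F10. Cross-metathesis with excess 39 (second-generation Hoveyda–Grubbs catalyst), which for 2-substituted acroleins is known to be (E)-selective, gives the (E)-enal F11. Aqueous HF in MeCN removes the peroxyketal, the dimethyl acetal and the silyl ether to give the hydroperoxy dialdehyde F12, which should close spontaneously onto the C15 aldehyde to give 42.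

**Further compounds**
F1 | step 11 | methyl 2,6-dimethyl-3-(2-methylbut-3-en-2-yl)-5-(triisopropylsilyloxy)benzoate | COC(=O)c1c(C)c(O[Si](C(C)C)(C(C)C)C(C)C)cc(C(C)(C)C=C)c1C
F2 | step 11 | methyl 3-hydroxy-2,6-dimethyl-5-(2-methylbut-3-en-2-yl)benzoate | COC(=O)c1c(C)c(O)cc(C(C)(C)C=C)c1C
F3 | step 11 | racemic methyl 6-allyl-2,6-dimethyl-5-(2-methylbut-3-en-2-yl)-3-oxocyclohexa-1,4-diene-1-carboxylate | COC(=O)C1=C(C)C(=O)C=C(C(C)(C)C=C)C1(C)CC=C
F4 | step 11 | racemic bicyclic dienone | COC(=O)C1=C(C)C(=O)C=C2C(C)(C)C=CCC12C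
F5 | step 11 | (8aR)-bicyclic dienone (enantiomer of 19) | COC(=O)C1=C(C)C(=O)C=C2C(C)(C)C=CC[C@@]12C
F6 | step 22 | 9β-(1-hydroxyprop-2-enyl) decalin, C11 epimers | C=C1[C@H](C(O)C=C)[C@@]2(C)CCCC(C)(C)[C@@H]2C[C@@H]1O[Si](C)(C)C(C)(C)C
F7 | step 22 | 9β-acryloyl decalin (vinyl ketone) | C=C1[C@H](C(=O)C=C)[C@@]2(C)CCCC(C)(C)[C@@H]2C[C@@H]1O[Si](C)(C)C(C)(C)C
F8 | step 22 | (11R)-allylic alcohol | C=C1[C@H]([C@H](O)C=C)[C@@]2(C)CCCC(C)(C)[C@@H]2C[C@@H]1O[Si](C)(C)C(C)(C)C
F9 | step 22 | (11R)-allylic mesylate | C=C1[C@H]([C@H](OS(C)(=O)=O)C=C)[C@@]2(C)CCCC(C)(C)[C@@H]2C[C@@H]1O[Si](C)(C)C(C)(C)C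
F10 | step 26 | 2-methoxyprop-2-yl peroxyketal of 35 | C=C1[C@H]([C@@H](OOC(C)(C)OC)C=C)[C@@]2(C)CCCC(C)(C)[C@@H]2C[C@@H]1O[Si](C)(C)C(C)(C)C
F11 | step 26 | (12E)-enal peroxyketal with C15 dimethyl acetal | C=C1[C@H]([C@@H](OOC(C)(C)OC)/C=C(/C=O)CC(OC)OC)[C@@]2(C)CCCC(C)(C)[C@@H]2C[C@@H]1O[Si](C)(C)C(C)(C)C
F12 | step 26 | (11S,12E)-11-hydroperoxy-7β-hydroxy-15,16-dialdehyde (open form of 42) | C=C1[C@H]([C@@H](OO)/C=C(/C=O)CC=O)[C@@]2(C)CCCC(C)(C)[C@@H]2C[C@@H]1O
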